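(The readings come from a simulation from invented constants; noise was put on by code.)

Early times give you the rate. At 3.00 min the elm run has E down to 17 %, which with one X used per E reads as k = 0.660 M⁻¹ min⁻¹, a reading that carries the scatter. The decision is whether to keep this flask's charge and stop at 25 min.

| setting | ash | elm | flask |
|---|---|---|---|
| E | 0.71 M | 0.71 M | 0.71 M |
| X | 0.57 M | 1.3 M | 0.852 M |
| G | 0.355 M | 0.355 M | 0.355 M |
| remark | run made earlier | run made earlier |  |
| time |  |  | 25 min |

| run | time / min | E / % | D / % |
|---|---|---|---|
| ash | 3.00 | 46 | 55 |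
| ash | 6.00 | 36 | 63 |
| ash | 10.0 | 28 | 68 |
| ash | 12.0 | 28 | 65 |
| ash | 15.0 | 22 | 70 |
| ash | 20.0 | 19 | 69 |
| elm | 3.00 | 17 | 83 |
| elm | 6.00 | 6 | 92 |
| elm | 10.0 | 3 | 97 |
| elm | 12.0 | 2 | 97 |
| elm | 15.0 | 0 | 100 |
| elm | 20.0 | 0 | 98 |

(scatter of a reading: 1.5 percentage points)

- what has gone from E into another species counts as reacted, even if it can come back
- the earlier runs do not show how much of X is bound; that part of a forecast is a guess

1. part of the E that has reacted at 25 min
2. share of the unused X that is free and not bound as J, at 25 min

1. The flask holds a spare of 0.142 M of X beyond one per E.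

2. As [X] nears that spare, [E] decays with a lifetime of 10.7 min: this is the spare-X clock, one over k times the spare, a pseudo-first-order lifetime.

3. The same law puts [X]/[E] at 12.5 by 25 min. Taking [X] as the spare gives [E] = 0.0114 M. Put that back, with [X] as spare plus [E], and [E] = 0.0123 M, below the spare, so my c is 98.3 %.

4. One doubt remains: at 20.0 min the ash run's readings of E and D fall short of the E charged by 0.0852 M. That is a shortfall of E, and the runs do not show how much X is bound; if X is held away in that measure, the spare shrinks and the clock lengthens. So keep the charge and the time, and measure free X at the stop.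

The forecast, a little below my c, gives c 97 % (94 % to 99.5 %) and fr 85 % (60 % to 97 %), saying of the latter “This is a guess”.

The flask gives c 93.5 % and fr 10.3 %.

    X + Q ⇌ J, settled at all times (K = 3600 M⁻¹)
    Q + G ⇌ L, settled at all times (K = 2.51 × 10⁵ M⁻¹)
    E + X → Q + D (k = 0.0132 M⁻¹ s⁻¹)
    E + Q ⇌ Z, settled at all times (K = 430 M⁻¹)

At 25 min this flask has not come to rest. J stands at 0.212 M, more than the spare, and free X at 2.9 % of its charge. With that [X] in place of the spare, the clock reads 62.2 min, longer than 10.7 min. By 250 min c reaches 98.8 % and D goes from 86.8 % to 90.2 %, while J is then 0.208 M.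

On a neighbour flask charged with 2.1 M of X, the spare gives a clock of 1.09 min, so 25 min is 22.9 clocks and my c for it is close to 100 %. That neighbour flask gives c 100 %, with 0 % of E and 49 % of X left free.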